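**Retrosynthetic overview**
1. The target ⇒ three-component union at C1′ of 2,4-diformylphloroglucinol, a C1-formyl cryptomeridiol-type diol and an isobutyl radical, through an o-quinone methide (arene attached last).
2. The diol ⇒ key C–O disconnection: both tertiary carbinols (C4–O with its stereocentre, and C11–O) from one double Markovnikov hydration of a selina-3,11-diene 1β-ester.
3. The Δ3 alkene and the trans ring fusion ⇒ C3–N bond formation on an allylic alcohol (Mitsunobu with a sulfonyl hydrazide), then loss of N2 with hydrogen delivery to C5.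
4. Ring A ⇒ Michael/aldol (Robinson-type) annulation of a chiral imine of (+)-dihydrocarvone with ethyl (E)-4-oxohex-2-enoate, setting C10 and C1.
5. Ring order: ring B from the chiral pool, ring A by annulation, ring-A redox adjustment, arene last.

Assumption and convention: commercial (+)-dihydrocarvone (a mixture of C2 epimers) is used as such because C2 is enolised in step 2; eudesmane numbering is used for the decalin (ring A = C1–C5 and C10, ring B = C5–C10, C1′ = benzylic carbon on C1, C11 = side-chain carbon on C7), and β means the face of the C10 methyl.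

**Step 1**
Reactants: 1 ethyl (E)-4-chloro-4-oxobut-2-enoate
Product: 2 ethyl (E)-4-oxohex-2-enoate
Conditions: Et2Zn (0.55 equiv), Pd(PPh3)4 (2 mol%), THF, 0 °C
Reagents that add atoms: diethylzinc, CC[Zn]CC
Why: Negishi-type acylation of the acid chloride by the organozinc gives the ethyl ketone without touching the enoate, and the (E)-alkene is retained.

**Step 2**
Reactants: 3 (+)-dihydrocarvone; 4 (R)-1-phenylethylamine; 2 ethyl (E)-4-oxohex-2-enoate
Product: 7 diketo ester ethyl (2R)-2-[(1S,4R)-1-methyl-2-oxo-4-(prop-1-en-2-yl)cyclohexyl]-4-oxohexanoate, via ketimine 5 (not isolated), via Michael-adduct imine 6 (not isolated)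
Conditions: (a) TsOH (cat.), toluene, reflux, Dean–Stark; (b) 2 (1.1 equiv), THF, 0 °C to rt; (c) 10% aq. AcOH, rt
Reagents that add atoms: water, O
Why: d'Angelo asymmetric Michael addition, in which the more substituted secondary-enamine tautomer of 5 adds through a compact aza-ene-like transition state to the enoate carbon β to the ketone (the stronger acceptor) on the face dictated by the (R)-phenylethyl group, setting the quaternary C10 (S, methyl cis to isopropenyl) and, with the (E)-acceptor endo, C1 (ester β, which is also the thermodynamic epimer), while C7 comes from the chiral pool.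

**Step 3**
Reactants: 7 diketo ester
Product: 9 enone ester ethyl (1R,6R,8aS)-4,8a-dimethyl-3-oxo-6-(prop-1-en-2-yl)-1,2,3,5,6,7,8,8a-octahydronaphthalene-1-carboxylate, via aldol ketol 8 (not isolated)
Conditions: NaOEt (0.3 equiv), EtOH, 0 to 50 °C
Reagents that add atoms: none
Why: Intramolecular aldol condensation (second half of a Robinson annulation) closes ring A from the ethyl-ketone methylene onto the ring ketone, dehydration to the tetrasubstituted enone drives it, and ethoxide matches the ester and equilibrates C1 to the equatorial β-ester.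

**Step 4**
Reactants: 9 enone ester
Product: 10 3β-allylic alcohol (3S)
Conditions: NaBH4, CeCl3·7H2O, MeOH, −20 °C
Reagents that add atoms: none
Why: Luche 1,2-reduction, in which hydride attacks C3 axially from the α face anti to the C10 methyl to give the equatorial 3β-alcohol and leaves the ester intact.

**Step 5**
Reactants: 10 3β-allylic alcohol
Product: 13 diene ester (Δ3; 5α-H; 1β-CO2Et; 7β-isopropenyl), via allylic sulfonylhydrazine 11 (not isolated), via allylic diazene 12 (not isolated)
Conditions: 2-nitrobenzenesulfonylhydrazide (NBSH), PPh3, DEAD, THF, −30 °C, then rt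
Reagents that add atoms: none
Why: Myers reductive 1,3-transposition, in which Mitsunobu displacement forms the C3–N bond with inversion (3α), sulfinate loss gives the allylic diazene, and its suprafacial retro-ene loss of N2 delivers hydrogen to the α face of C5, setting the trans ring fusion and moving the alkene to C3=C4.

**Step 6**
Reactants: 13 diene ester
Product: 14 diol ester (4α-OH; 11-OH; 1β-CO2Et)
Conditions: Mn(dpm)3 [tris(2,2,6,6-tetramethylheptane-3,5-dionato)manganese] (10 mol%), PhSiH3 (4 equiv), O2 (1 atm), iPrOH/CH2Cl2, 0 °C to rt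
Reagents that add atoms: dioxygen, O=O
Why: Mukaiyama-type hydrogen-atom-transfer hydration (the key C–O bond-forming step), in which Markovnikov hydrogen-atom transfer gives the tertiary C4 and C11 radicals and O2 traps the C4 radical from the equatorial α face because the axial β face is blocked by the 1,3-diaxial C10 methyl, giving the 4α-OH/4β-CH3 (4R) carbinol together with the C11 carbinol after in-situ reduction of the peroxides.

**Step 7**
Reactants: 14 diol ester
Product: 15 diol aldehyde (1β-CHO)
Conditions: iBu2AlH (3.5 equiv), CH2Cl2, −78 °C; aq. potassium sodium tartrate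
Reagents that add atoms: none
Why: Partial ester reduction, in which two equivalents are consumed by the tertiary hydroxyls and the hindered aluminium hemiacetal is stable at −78 °C and releases the aldehyde on work-up, with C1 remaining in its equatorial (thermodynamic) configuration.

**Step 8**
Reactants: 16 phloroglucinol
Product: 18 2,4,6-trihydroxybenzene-1,3-dicarbaldehyde, via bis(iminium) salt 17 (not isolated)
Conditions: POCl3 (2.2 equiv), DMF, 1,4-dioxane, 0 °C to rt; then H2O
Reagents that add atoms: N,N-dimethylformamide, CN(C)C=O; water, O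
Why: Vilsmeier–Haack formylation, in which the chloroiminium electrophile substitutes the electron-rich ring twice, the bis(iminium) salt precipitates before a third substitution, and hydrolysis gives the dialdehyde.

**Step 9**
Reactants: 19 trimethoxy(2-methylpropyl)silane; 20 catechol
Product: 21 triethylammonium bis(catecholato)isobutylsilicate
Conditions: Et3N, THF, reflux
Reagents that add atoms: triethylamine, CCN(CC)CC
Why: Ligand exchange at silicon, in which two catecholates displace three methoxides to give the bench-stable pentacoordinate silicate, a known class of easily oxidised primary-alkyl radical precursors.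

**Step 10**
Reactants: 15 diol aldehyde; 18 2,4,6-trihydroxybenzene-1,3-dicarbaldehyde; 21 triethylammonium bis(catecholato)isobutylsilicate
Product: 23 target, via o-quinone methide 22 (not isolated)
Conditions: L-proline (20 mol%), DMSO, 40 °C; then 21 (1.5 equiv), 4CzIPN (2 mol%), blue LEDs (450 nm), 25 °C, Ar
Reagents that add atoms: none
Why: Proposed new method: proline-catalysed Knoevenagel condensation of the only free ring carbon of 18 with aldehyde 15 gives o-quinone methide 22 (the condensation known from euglobal-type hetero-Diels–Alder chemistry and from three-component reductive alkylation of 1,3-dicarbonyls); photoexcited 4CzIPN oxidises silicate 21 (about +0.75 V vs SCE, the most easily oxidised species present) to the nucleophilic isobutyl radical, which adds to the electrophilic exocyclic carbon of 22, and the aryloxyl radical is reduced by the 4CzIPN radical anion and protonated by Et3NH+, so the cycle is redox-neutral; C1′ (S) is set because, with C1–H eclipsing the exocyclic C=C to avoid A(1,3) strain, the radical adds to the face anti to the quaternary C10; closest known reaction type: photoredox Giese-type 1,6-addition of alkylsilicates and related radical precursors to para-quinone methides.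

**Compound list**
1 | ethyl (E)-4-chloro-4-oxobut-2-enoate (monoethyl fumarate acid chloride) | CCOC(=O)/C=C/C(Cl)=O | starting material
2 | ethyl (E)-4-oxohex-2-enoate | CCOC(=O)/C=C/C(=O)CC | intermediate
3 | (+)-dihydrocarvone, (2R,5R)-2-methyl-5-(prop-1-en-2-yl)cyclohexan-1-one | C[C@@H]1CC[C@@H](C(C)=C)CC1=O | starting material
4 | (R)-1-phenylethylamine | C[C@@H](N)c1ccccc1 | starting material
5 | ketimine, (5R)-2-methyl-N-[(1R)-1-phenylethyl]-5-(prop-1-en-2-yl)cyclohexan-1-imine (C2 epimerises through the enamine tautomer) | CC1CC[C@@H](C(C)=C)CC1=N[C@H](C)c1ccccc1 | intermediate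
6 | Michael-adduct imine, the N-[(1R)-1-phenylethyl] imine of the ring ketone of 7 | CCOC(=O)[C@H](CC(=O)CC)[C@]1(C)CC[C@@H](C(C)=C)CC1=N[C@H](C)c1ccccc1 | intermediate
7 | diketo ester, ethyl (2R)-2-[(1S,4R)-1-methyl-2-oxo-4-(prop-1-en-2-yl)cyclohexyl]-4-oxohexanoate | CCOC(=O)[C@H](CC(=O)CC)[C@]1(C)CC[C@@H](C(C)=C)CC1=O | intermediate
8 | aldol ketol, ring A closed, 3-oxo, 4-CH3, 5-OH (C4/C5 epimers), 1β-CO2Et, 7β-isopropenyl, 10β-CH3 | CCOC(=O)[C@@H]1CC(=O)C(C)C2(O)C[C@H](C(C)=C)CC[C@]21C | intermediate
9 | enone ester, ethyl (1R,6R,8aS)-4,8a-dimethyl-3-oxo-6-(prop-1-en-2-yl)-1,2,3,5,6,7,8,8a-octahydronaphthalene-1-carboxylate (Δ4-3-one, 1β-CO2Et, 7β-isopropenyl, 10β-CH3) | CCOC(=O)[C@@H]1CC(=O)C(C)=C2C[C@H](C(C)=C)CC[C@]21C | intermediate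
10 | 3β-allylic alcohol (3S), Δ4, otherwise as 9 | CCOC(=O)[C@@H]1C[C@H](O)C(C)=C2C[C@H](C(C)=C)CC[C@]21C | intermediate
11 | allylic sulfonylhydrazine, 3α-N(NH2)SO2(2-nitrophenyl), Δ4 | CCOC(=O)[C@@H]1C[C@@H](N(N)S(=O)(=O)c3ccccc3[N+](=O)[O-])C(C)=C2C[C@H](C(C)=C)CC[C@]21C | intermediate
12 | allylic diazene, 3α-N=NH, Δ4 | CCOC(=O)[C@@H]1C[C@@H](N=N)C(C)=C2C[C@H](C(C)=C)CC[C@]21C | intermediate
13 | diene ester, trans-decalin with C3=C4(CH3), 5α-H, 1β-CO2Et, 7β-isopropenyl, 10β-CH3 | CCOC(=O)[C@@H]1CC=C(C)[C@@H]2C[C@H](C(C)=C)CC[C@]21C | intermediate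
14 | diol ester, 4α-OH/4β-CH3, 7β-C(CH3)2OH, 5α-H, 10β-CH3, 1β-CO2Et | CCOC(=O)[C@@H]1CC[C@@](C)(O)[C@@H]2C[C@H](C(C)(C)O)CC[C@]21C | intermediate
15 | diol aldehyde, as 14 with 1β-CHO | O=C[C@@H]1CC[C@@](C)(O)[C@@H]2C[C@H](C(C)(C)O)CC[C@]21C | intermediate
16 | phloroglucinol (benzene-1,3,5-triol) | Oc1cc(O)cc(O)c1 | starting material
17 | bis(iminium) salt, 2,4-bis(dimethyliminiomethyl)phloroglucinol dichloride | C[N+](C)=Cc1c(O)cc(O)c(C=[N+](C)C)c1O.[Cl-].[Cl-] | intermediate
18 | 2,4,6-trihydroxybenzene-1,3-dicarbaldehyde | O=Cc1c(O)cc(O)c(C=O)c1O | intermediate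
19 | trimethoxy(2-methylpropyl)silane | CC(C)C[Si](OC)(OC)OC | starting material
20 | catechol (benzene-1,2-diol) | Oc1ccccc1O | starting material
21 | triethylammonium bis(benzene-1,2-diolato)(2-methylpropyl)silicate | CC(C)C[Si-]12(Oc3ccccc3O1)Oc1ccccc1O2.CC[NH+](CC)CC | intermediate
22 | o-quinone methide, exocyclic C1′H=C on the diformyl-dihydroxy-cyclohexadienone ring, C1′ attached to C1β of the diol decalin | O=C1C(C=O)=C(O)C(C=O)=C(O)C1=C[C@@H]1CC[C@@](C)(O)[C@@H]2C[C@H](C(C)(C)O)CC[C@]21C | intermediate
23 | 5-[(1S)-1-[(1S,4R,4aR,6R,8aS)-4-hydroxy-6-(2-hydroxypropan-2-yl)-4,8a-dimethyldecahydronaphthalen-1-yl]-3-methylbutyl]-2,4,6-trihydroxybenzene-1,3-dicarbaldehyde | CC(C)C[C@H](c1c(O)c(C=O)c(O)c(C=O)c1O)[C@@H]1CC[C@@](C)(O)[C@@H]2C[C@H](C(C)(C)O)CC[C@]21C | target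

**Step count**
Total: 10 steps (7 in the main line from 3, plus the preparations of 2, 18 and 21).
Longest linear sequence: 8 steps (steps 1–7 and 10).

**Steps most likely to fail, with fallbacks**

The Mitsunobu/diazene transposition of step 5 may suffer from elimination to the 2,4-diene or from SN2′ attack at the hindered allylic position. The fallback sets out from allylic alcohol 10. Formylation (HCO2H, Ac2O, pyridine, 0 °C) gives the 3β-allylic formate F1. Tsuji–Mandai hydrogenolysis (Pd(OAc)2, PBu3, 1,4-dioxane, reflux) then ionises the formate anti to palladium and delivers hydride from the metal to the more substituted terminus C5 on the α face. This gives the trans-fused diene ester 13, where the fallback rejoins the route.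

The radical double hydration of step 6 may give insufficient facial selectivity at C4 or incomplete conversion of the ring alkene. The fallback sets out from diene ester 13 and forms both C–O bonds by ionic chemistry. mCPBA (2.5 equiv, NaHCO3, CH2Cl2, 0 °C) epoxidises the ring alkene from the α face and also the isopropenyl group, giving the bis-epoxide F2 (C11 epimers, inconsequential). LiAlH4 (THF, reflux) opens both epoxides at the less substituted carbon and reduces the ester, giving the triol F3 with the 4α-OH and the C11 carbinol. TEMPO (cat.)/PhI(OAc)2 in CH2Cl2 oxidises only the primary alcohol, so the fallback comes back at diol aldehyde 15 and step 7 is not needed.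

The new three-component radical coupling of step 10 may fail through slow condensation of the hindered aldehyde, premature quenching of the radical, or bis-aryl methane formation. The fallback sets out from 15 and 18 and uses polar, known reaction types. Condensation in NaOAc/AcOH at 60 °C in the presence of (2-methylallyl)trimethylsilane traps the same o-quinone methide in a Hosomi–Sakurai-type allylation, under the same A(1,3)-controlled facial bias, to give the methallyl adduct F4. Homogeneous hydrogenation (H2 1 atm, RhCl(PPh3)3, benzene/EtOH, rt) reduces only the 1,1-disubstituted alkene, and the fallback comes back at the target 23.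

**Further compounds**
F1 | step 5 | 3β-allylic formate of 10 (3β-OCHO, Δ4, 1β-CO2Et, 7β-isopropenyl, 10β-CH3) | CCOC(=O)[C@@H]1C[C@H](OC=O)C(C)=C2C[C@H](C(C)=C)CC[C@]21C
F2 | step 6 | bis-epoxide of 13 (3α,4α-epoxide; 11,12-epoxide as C11 epimers; 1β-CO2Et) | CCOC(=O)[C@@H]1C[C@H]3O[C@@]3(C)[C@@H]2C[C@H](C4(C)CO4)CC[C@]21C
F3 | step 6 | triol (1β-CH2OH, 4α-OH/4β-CH3, 7β-C(CH3)2OH, 5α-H, 10β-CH3) | OC[C@@H]1CC[C@@](C)(O)[C@@H]2C[C@H](C(C)(C)O)CC[C@]21C
F4 | step 10 | methallyl adduct (the target with a 2-methylprop-2-enyl group on C1′ in place of isobutyl) | C=C(C)C[C@H](c1c(O)c(C=O)c(O)c(C=O)c1O)[C@@H]1CC[C@@](C)(O)[C@@H]2C[C@H](C(C)(C)O)CC[C@]21C
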